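**Plan**

- Numbering used throughout: C1 lactone C=O, C2 its CH2, C3 the peroxy CH, C4 the fusion carbon (CH3, lactone O), C5 the ring CH2, C6 the carbon with CH3 and the chain.
- Enabling feature: C3 and C6 stand 1,4 to each other across C4–C5 and both carry a peroxide oxygen. The O–O unit of the 1,2-dioxane can therefore take the place of a C3–C6 bond in a cyclobutanol fused to the γ-lactone.
- Retrosynthetic cuts, in order: C6–CH3 (methyl onto a peroxycarbenium ion); O–C3 and O–C6 (back to the C3–C6 bond of the cyclobutanol); C6–chain (Grignard addition to a cyclobutanone); C3–C6 and C4–C5 ([2+2] on α-angelica lactone); phenyl–chain.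
- Forward order: the lactone ring is present from the start, the cyclobutane is fused onto it, the chain is joined at C6, O2 expands the four-membered ring to the 1,2-dioxane, and the C6 methyl comes last.
- Stereochemistry: C4 (with cis C3) from the auxiliary-controlled [2+2]; C3–O from the cis ring fusion that the peroxide closure demands; C6 from axial methyl delivery cis to the lactone oxygen.

Key step: step 5

Assumption: the sense of induction of the C2-symmetric keteniminium salt on this enol lactone cannot be predicted with confidence; the route is written with the (2R,5R)-amine, and the (2S,5S)-amine would be used in the same way if the first cycloaddition favours the (1R,5R)-ketone.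

**Step 1**
Reactants: 1 bromobenzene; 2 1,12-dibromododecane
Product: 4 (12-bromododecyl)benzene, via phenylmagnesium bromide 3 (not isolated)
Conditions: Mg, THF, rt; then 2 (3 equiv), Li2CuCl4 (3 mol %), THF, −10 → 0 °C
Reagents that add atoms: none
Why: Copper-catalysed Grignard–alkyl bromide cross-coupling of the Kochi type; the threefold excess of dibromide should hold double arylation down, the unchanged dibromide is removed by distillation, and no stereocentre is involved.

**Step 2**
Reactants: 5 (2R,5R)-2,5-dimethylpyrrolidine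
Product: 6 1-[(2R,5R)-2,5-dimethylpyrrolidin-1-yl]ethan-1-one
Conditions: Ac2O, Et3N, CH2Cl2, 0 °C → rt
Reagents that add atoms: acetic anhydride, CC(=O)OC(C)=O
Why: Plain N-acetylation of a secondary amine, which leaves both auxiliary stereocentres untouched.

**Step 3**
Reactants: 6 1-[(2R,5R)-2,5-dimethylpyrrolidin-1-yl]ethan-1-one; 7 α-angelica lactone (5-methylfuran-2(3H)-one)
Product: 10 (1S,5S)-1-methyl-2-oxabicyclo[3.2.0]heptane-3,6-dione, via keteniminium triflate 8 (not isolated), via cyclobutaniminium triflate 9 (not isolated)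
Conditions: Tf2O, CH2Cl2, −20 °C; then 2,6-di-tert-butyl-4-methylpyridine, 7 (2 equiv), → 40 °C; then H2O, rt
Reagents that add atoms: water, O
Why: Keteniminium–olefin [2+2] cycloaddition of the Ghosez type: the electrophilic central carbon of 8 should bond to the enol-lactone CH (C3) and the oxygen-stabilised cation at C4 is closed by the enamine carbon (C5), so the iminium carbon becomes C6 next to C3; the ring allows only cis fusion, the C2-symmetric pyrrolidine is relied on to choose the alkene face and so sets C4 and C3 together, and water hydrolyses 9 to the ketone (enantiomeric purity to be checked on a chiral phase and raised by recrystallisation if needed).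

**Step 4**
Reactants: 4 (12-bromododecyl)benzene; 10 (1S,5S)-1-methyl-2-oxabicyclo[3.2.0]heptane-3,6-dione
Product: 12 (1S,5R)-6-hydroxy-1-methyl-6-(12-phenyldodecyl)-2-oxabicyclo[3.2.0]heptan-3-one as its C6 epimers, via 12-phenyldodecylmagnesium bromide 11 (not isolated)
Conditions: 4, Mg, THF, 45 °C; then added to 10 and anhydrous CeCl3 (1.5 equiv), THF, −78 °C; sat. aq. NH4Cl
Reagents that add atoms: none
Why: CeCl3-promoted 1,2-addition of a Grignard reagent (Imamoto conditions): the oxophilic, weakly basic reagent should add to the strained ketone at −78 °C faster than it enolises it (which would expel the β-lactone oxygen) or attacks the lactone; attack from the convex face is expected, but the carbinol configuration is erased in step 5.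

**Step 5**
Reactants: 12 (1S,5R)-6-hydroxy-1-methyl-6-(12-phenyldodecyl)-2-oxabicyclo[3.2.0]heptan-3-one; 13 dioxygen
Product: 15 (4aS,7aS)-3-hydroxy-4a-methyl-3-(12-phenyldodecyl)tetrahydro-3H-furo[3,2-c][1,2]dioxin-6(4H)-one as its hemiketal epimers, via hydroperoxy ketone 14 (not isolated)
Conditions: Co(acac)2 (20 mol %), O2 (1 atm), MeCN, 40 °C
Reagents that add atoms: dioxygen (13), O=O
Why: Divalent cobalt and O2 should give a trivalent cobalt alkoxide of 12 whose homolysis releases the cyclobutyloxy radical; β-scission of the C3–C6 bond, capture of O2 at C3 and hydrogen transfer give hydroperoxy ketone 14, which closes on the C6 carbonyl. The closest known reaction type is the Co(acac)2/O2 oxidative ring expansion of tertiary cyclobutanols to 1,2-dioxan-3-ols. The 1,2-dioxane closes by 6-exo-trig addition of the hydroperoxide oxygen to the C6 carbonyl (peroxyhemiketal formation). The new stereocentre C3 is fixed by the ring fusion: only the hydroperoxide cis to the C5 side chain can reach C6, so the bicyclic product can only be cis-fused, while C4 is carried through untouched and C6 stays an unassigned hemiketal. The step needs β-scission toward C3 and not toward C5 or the chain, which the secondary character of the C3 radical and the release of ring strain secure; the face of O2 capture is not secured by the substrate, so the trans hydroperoxide, which stays open-chain and is separated, lowers the yield but cannot contaminate 15.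

**Step 6**
Reactants: 15 (4aS,7aS)-3-hydroxy-4a-methyl-3-(12-phenyldodecyl)tetrahydro-3H-furo[3,2-c][1,2]dioxin-6(4H)-one
Product: 16 (4aS,7aS)-4a-methyl-6-oxo-3-(12-phenyldodecyl)hexahydro-3H-furo[3,2-c][1,2]dioxin-3-yl acetate as its ketal epimers
Conditions: Ac2O, pyridine, DMAP (cat.), CH2Cl2, 0 °C
Reagents that add atoms: acetic anhydride, CC(=O)OC(C)=O
Why: O-Acetylation of the tertiary peroxyhemiketal hydroxyl, as known for 1,2-dioxan-3-ols, installs an ionisable leaving group; pyridine at 0 °C is too weak a base for Kornblum–DeLaMare cleavage at C3–H or β-elimination of the peroxide from the lactone, and both acetate epimers converge on one cation in step 7.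

**Step 7**
Reactants: 16 (4aS,7aS)-4a-methyl-6-oxo-3-(12-phenyldodecyl)hexahydro-3H-furo[3,2-c][1,2]dioxin-3-yl acetate
Product: 18 plakortolide L [(3S,4aS,7aS)-3,4a-dimethyl-3-(12-phenyldodecyl)tetrahydro-3H-furo[3,2-c][1,2]dioxin-6(4H)-one], via peroxycarbenium ion 17 (not isolated)
Conditions: Me3Al (3 equiv), CH2Cl2, −78 → −20 °C; aq. potassium sodium tartrate
Reagents that add atoms: trimethylaluminium, C[Al](C)C
Why: Proposed new method: Me3Al should ionise the tertiary peroxyketal acetate to peroxycarbenium ion 17 paired with Me3Al(OAc)−, and the aluminate (or a second Me3Al) then transfers methyl to C6; the closest known reaction types are the Lewis-acid-mediated substitution of cyclic peroxyketals by allylsilanes and silyl enol ethers through peroxycarbenium ions and the Me3Al C-methylation of anomeric acetates and fluorides, which peroxide bridges are known to survive; C6 should be set by axial, chair-like attack on the half-chair cation from the face of the lactone oxygen, because the opposite chair-like approach runs 1,3-diaxial into the C4 methyl group, so the new methyl ends up axial and cis to the lactone oxygen and the chain equatorial.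

**Compound list**

1 | bromobenzene | Brc1ccccc1 | starting material
2 | 1,12-dibromododecane | BrCCCCCCCCCCCCBr | starting material
3 | phenylmagnesium bromide (formed in the flask, not isolated) | Br[Mg]c1ccccc1 | intermediate
4 | (12-bromododecyl)benzene | BrCCCCCCCCCCCCc1ccccc1 | intermediate
5 | (2R,5R)-2,5-dimethylpyrrolidine | C[C@@H]1CC[C@@H](C)N1 | starting material
6 | 1-[(2R,5R)-2,5-dimethylpyrrolidin-1-yl]ethan-1-one | C[C@@H]1CC[C@@H](C)N1C(C)=O | intermediate
7 | α-angelica lactone (5-methylfuran-2(3H)-one) | CC1=CCC(=O)O1 | starting material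
8 | 1-ethenylidene-(2R,5R)-2,5-dimethylpyrrolidin-1-ium triflate (keteniminium salt, not isolated) | C[C@@H]1CC[C@@H](C)[N+]1=C=C.[O-]S(=O)(=O)C(F)(F)F | intermediate
9 | (2R,5R)-2,5-dimethyl-1-[(1S,5R)-1-methyl-3-oxo-2-oxabicyclo[3.2.0]heptan-6-ylidene]pyrrolidin-1-ium triflate (cis-fused cyclobutaniminium salt, not isolated) | C[C@@H]1CC[C@@H](C)[N+]1=C1C[C@]2(C)OC(=O)C[C@H]12.[O-]S(=O)(=O)C(F)(F)F | intermediate
10 | (1S,5S)-1-methyl-2-oxabicyclo[3.2.0]heptane-3,6-dione (cis-fused) | O=C1C[C@]2(C)OC(=O)C[C@H]12 | intermediate
11 | 12-phenyldodecylmagnesium bromide (not isolated) | Br[Mg]CCCCCCCCCCCCc1ccccc1 | intermediate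
12 | (1S,5R)-6-hydroxy-1-methyl-6-(12-phenyldodecyl)-2-oxabicyclo[3.2.0]heptan-3-one (cis-fused, C6 epimers) | OC1(CCCCCCCCCCCCc2ccccc2)C[C@]2(C)OC(=O)C[C@H]12 | intermediate
13 | dioxygen | O=O | starting material
14 | (4S,5S)-4-hydroperoxy-5-methyl-5-(2-oxo-14-phenyltetradecyl)dihydrofuran-2(3H)-one (not isolated) | O=C(CCCCCCCCCCCCc1ccccc1)C[C@]1(C)OC(=O)C[C@@H]1OO | intermediate
15 | (4aS,7aS)-3-hydroxy-4a-methyl-3-(12-phenyldodecyl)tetrahydro-3H-furo[3,2-c][1,2]dioxin-6(4H)-one (cis-fused, hemiketal epimers) | OC1(CCCCCCCCCCCCc2ccccc2)C[C@]2(C)OC(=O)C[C@@H]2OO1 | intermediate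
16 | (4aS,7aS)-4a-methyl-6-oxo-3-(12-phenyldodecyl)hexahydro-3H-furo[3,2-c][1,2]dioxin-3-yl acetate (ketal epimers) | CC(=O)OC1(CCCCCCCCCCCCc2ccccc2)C[C@]2(C)OC(=O)C[C@@H]2OO1 | intermediate
17 | C6 peroxycarbenium ion of the bicyclic peroxylactone with acetoxytrimethylaluminate counter-ion (not isolated) | [O+]1=C(CCCCCCCCCCCCc3ccccc3)C[C@]2(C)OC(=O)C[C@@H]2O1.C[Al-](C)(C)OC(C)=O | intermediate
18 | plakortolide L, (3S,4aS,7aS)-3,4a-dimethyl-3-(12-phenyldodecyl)tetrahydro-3H-furo[3,2-c][1,2]dioxin-6(4H)-one | C[C@]1(CCCCCCCCCCCCc2ccccc2)C[C@]2(C)OC(=O)C[C@@H]2OO1 | target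

**Step count**

Total steps: 7. Longest linear sequence: 6 steps (5 → 6 → 10 → 12 → 15 → 16 → 18); the chain branch (1 → 4) joins at step 4.

**Steps most likely to fail**

1. Step 7 (carries the label).
   - What may go wrong: ionisation of the acetate may be overtaken by Lewis-acid-induced heterolysis of the O–O bond with alkyl migration (Hock/Criegee-type fragmentation); methyl may be transferred to peroxide oxygen; or methyl may arrive on the face of the C4 methyl group.
   - Fallback (known chemistry only): it sets out from cyclobutanol 12 and comes back at 18; the methyl carbon is put in as a methylene group before the peroxide is made.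
   - Silver-catalysed ring-opening chlorination of 12 (AgNO3 cat., K2S2O8, N-chlorosuccinimide, CH2Cl2/H2O) should give, through the same β-scission, (5S)-4-chloro-5-methyl-5-(2-oxo-14-phenyltetradecyl)dihydrofuran-2(3H)-one F1.
   - Non-basic Takai–Lombardo methylenation of the ketone (Zn, CH2Br2, TiCl4, THF) should give (5S)-4-chloro-5-methyl-5-(2-methylidene-14-phenyltetradecyl)dihydrofuran-2(3H)-one F2.
   - DBU then removes HCl to give (S)-5-methyl-5-(2-methylidene-14-phenyltetradecyl)furan-2(5H)-one F3.
   - Mukaiyama–Isayama peroxidation of the 1,1-disubstituted alkene (Co(thd)2 cat., thd = 2,2,6,6-tetramethylheptane-3,5-dionate, O2, Et3SiH, ClCH2CH2Cl) should give (5S)-5-methyl-5-[2-methyl-14-phenyl-2-(triethylsilylperoxy)tetradecyl]furan-2(5H)-one F4 as both epimers at the peroxy carbon.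
   - Tetrabutylammonium fluoride buffered with AcOH frees (5S)-5-(2-hydroperoxy-2-methyl-14-phenyltetradecyl)-5-methylfuran-2(5H)-one F5. Et2NH in CF3CH2OH closes the 1,2-dioxane by intramolecular oxa-Michael addition of the hydroperoxide to the butenolide, which can only give the cis fusion.
   - 18 is then separated by chromatography from its C6 epimer, (3R,4aS,7aS)-3,4a-dimethyl-3-(12-phenyldodecyl)tetrahydro-3H-furo[3,2-c][1,2]dioxin-6(4H)-one F6. C4 of 12 is kept throughout; the price is the loss of control at C6.

2. Step 3.
   - What may go wrong: slow cycloaddition of the enol lactone; acyl transfer from the O-acyl oxocarbenium intermediate instead of ring closure; isomerisation of 7 to the conjugated butenolide; or low facial induction by the auxiliary.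
   - Fallback: it sets out from 7 and comes back at 10; auxiliary control is replaced by a racemic ketene cycloaddition and a resolution.
   - Dichloroketene made in the flask (Cl3CCOCl, activated Zn dust, Et2O) should add to 7 with the same regiochemistry to give racemic cis-fused 7,7-dichloro-1-methyl-2-oxabicyclo[3.2.0]heptane-3,6-dione F7.
   - Zn in AcOH removes both chlorines to give racemic cis-fused 1-methyl-2-oxabicyclo[3.2.0]heptane-3,6-dione F8.
   - Ketalisation of the cyclobutanone with (R,R)-hydrobenzoin (TsOH cat., benzene, reflux with water removal) gives two diastereomers: the (4R,5R)-4,5-diphenyl-1,3-dioxolane ketal of the (1S,5S)-ketone F9 and the (4R,5R)-4,5-diphenyl-1,3-dioxolane ketal of the (1R,5R)-ketone F10.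
   - These are separated by chromatography or crystallisation, and F9 is hydrolysed (aq. HCl, THF) to 10.

3. Step 5.
   - What may go wrong: capture of O2 on the face of the C3 radical away from the side chain, which leaves an open hydroperoxide that cobalt then degrades; or partial scission toward C5.
   - Fallback: it sets out from 12 and comes back at 15; the radical oxygenation is replaced by an oxygen nucleophile that is delivered from the C6 side and therefore only cis.
   - Mn(OAc)3·2H2O with Cu(OAc)2 in AcOH should open 12 by the same alkoxy-radical β-scission. Divalent copper oxidises the C3 radical to the alkene, giving (S)-5-methyl-5-(2-oxo-14-phenyltetradecyl)furan-2(5H)-one F11.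
   - Urea–hydrogen peroxide with Et2NH (cat.) in CF3CH2OH should add H2O2 to the ketone to give (5S)-5-(2-hydroperoxy-2-hydroxy-14-phenyltetradecyl)-5-methylfuran-2(5H)-one F12, whose hydroperoxide adds to the butenolide (6-exo oxa-Michael) to give 15.

**Further compounds**

F1 | step 7 | (5S)-4-chloro-5-methyl-5-(2-oxo-14-phenyltetradecyl)dihydrofuran-2(3H)-one (C4 epimers) | O=C(CCCCCCCCCCCCc1ccccc1)C[C@]1(C)OC(=O)CC1Cl
F2 | step 7 | (5S)-4-chloro-5-methyl-5-(2-methylidene-14-phenyltetradecyl)dihydrofuran-2(3H)-one (C4 epimers) | C=C(CCCCCCCCCCCCc1ccccc1)C[C@]1(C)OC(=O)CC1Cl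
F3 | step 7 | (S)-5-methyl-5-(2-methylidene-14-phenyltetradecyl)furan-2(5H)-one | C=C(CCCCCCCCCCCCc1ccccc1)C[C@]1(C)OC(=O)C=C1
F4 | step 7 | (5S)-5-methyl-5-[2-methyl-14-phenyl-2-(triethylsilylperoxy)tetradecyl]furan-2(5H)-one (epimers at the peroxy carbon) | CC[Si](CC)(CC)OOC(C)(CCCCCCCCCCCCc1ccccc1)C[C@]1(C)OC(=O)C=C1
F5 | step 7 | (5S)-5-(2-hydroperoxy-2-methyl-14-phenyltetradecyl)-5-methylfuran-2(5H)-one (epimers at the peroxy carbon) | OOC(C)(CCCCCCCCCCCCc1ccccc1)C[C@]1(C)OC(=O)C=C1
F6 | step 7 | (3R,4aS,7aS)-3,4a-dimethyl-3-(12-phenyldodecyl)tetrahydro-3H-furo[3,2-c][1,2]dioxin-6(4H)-one (C6 epimer of 18) | C[C@@]1(CCCCCCCCCCCCc2ccccc2)C[C@]2(C)OC(=O)C[C@@H]2OO1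
F7 | step 3 | racemic cis-fused 7,7-dichloro-1-methyl-2-oxabicyclo[3.2.0]heptane-3,6-dione | O=C1C(Cl)(Cl)C2(C)OC(=O)CC12
F8 | step 3 | racemic cis-fused 1-methyl-2-oxabicyclo[3.2.0]heptane-3,6-dione | O=C1CC2(C)OC(=O)CC12
F9 | step 3 | (4R,5R)-4,5-diphenyl-1,3-dioxolane ketal at C6 of (1S,5S)-1-methyl-2-oxabicyclo[3.2.0]heptane-3,6-dione | C13(O[C@H](c4ccccc4)[C@@H](c4ccccc4)O3)C[C@]2(C)OC(=O)C[C@H]12
F10 | step 3 | (4R,5R)-4,5-diphenyl-1,3-dioxolane ketal at C6 of (1R,5R)-1-methyl-2-oxabicyclo[3.2.0]heptane-3,6-dione | C13(O[C@H](c4ccccc4)[C@@H](c4ccccc4)O3)C[C@@]2(C)OC(=O)C[C@@H]12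
F11 | step 5 | (S)-5-methyl-5-(2-oxo-14-phenyltetradecyl)furan-2(5H)-one | O=C(CCCCCCCCCCCCc1ccccc1)C[C@]1(C)OC(=O)C=C1
F12 | step 5 | (5S)-5-(2-hydroperoxy-2-hydroxy-14-phenyltetradecyl)-5-methylfuran-2(5H)-one | OOC(O)(CCCCCCCCCCCCc1ccccc1)C[C@]1(C)OC(=O)C=C1
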